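Ring atoms are numbered C1 (bears the side chain), C2, C3 (CHOH), C4, C5 (C–OMe), C6 (CHOAc); the side chain is C1' (CH2) and C2' (CHOAc). Compounds carry the numbers 1–23 of the steps and of the list after them.

## Analysis of the target

Target 23 is a cyclohexa-1,4-diene. C1 carries a (2R)-2-acetoxytridecyl chain, C3 a free hydroxyl, C5 the methoxy group of an enol ether (C4=C5) and C6 an acetate; C1=C2 is trisubstituted. There are three stereocentres. C3 (S) and C6 (S) are 1,4-related across the ring with their oxygens on opposite faces (trans). C2' (R) is separated from the ring by the C1' methylene and cannot be used to control the ring centres. Both ring carbinol carbons are doubly allylic, and the C3 hydroxyl is also the γ-hydroxyl of an enol ether. Loss of either ring oxygen therefore gives a cyclohexadienyl cation that is one proton away from an anisole, so acid must be avoided throughout the late stage; strong base threatens the acetates and C6–H. The three oxygens must end differentiated (OH at C3, OAc at C6 and C2'), which dictates the order of the last steps. The difficulty is to build a non-aromatic, unconjugated diene bearing an enol ether without conditions that aromatise or hydrolyse it. The strategy rests on C5: with its exocyclic methoxy group it is at the oxidation level of a methyl ester carbonyl. The C4=C5 bond can therefore be made from a C5 methyl ester and a vinyl group on C3 by carbonyl–olefin ring closure with a titanium alkylidene, the ester methoxy group becoming the enol ether methoxy group.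

## Retrosynthetic reasoning

23 ⇒ 22 ⇒ 21 ⇒ 20. The O–acyl bonds are made last and the O3–Si bond is cut last. Acetates cannot be present when the ring is closed, because their carbonyl groups would be olefinated like the C5 ester. The three oxygens are therefore carried as silyl ethers of two lability classes: the more robust one on O3, the more labile ones on O6 and O2'. Removing the labile pair from 20 gives diol 21, acetylation gives 22, and the final desilylation at O3 gives 23. This costs three steps but keeps the sensitive ring away from everything except near-neutral desilylation and basic acylation.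

20 ⇒ 18 (through alkylidene 19). The C4=C5 double bond is cut. This is the only ring bond whose formation creates no stereocentre and whose geometry the ring itself enforces. It also makes the acid-labile enol ether in the same step that closes the ring, so no acyclic enol ether has to be prepared or carried. The forward reaction must convert the terminal alkene on C3 of 18 into the C4 titanium alkylidene 19 and make it olefinate the C5 ester carbonyl. The Z geometry of C1=C2 in 18 holds C3 and C6, and with them the two reacting groups, on the same side.

18 ⇒ 17 ⇒ 16. The C6–H bond is cut back to a ketone. Setting C6 by reduction of α-keto ester 16 on an open chain makes its configuration independent of C3. The trans relation of the target is then a matter of choosing the catalyst antipode, not of ring conformational bias. Silylation of 17 then gives 18.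

16 ⇒ 13 + 14 (through alkenyllithium 15). The C1–C6 bond is cut between the trisubstituted alkene and the two-carbon unit C6–C5. Oxalate diester 14 delivers C6 and C5 at the right oxidation levels in one operation, with the ester methoxy group that will end up on C5. The forward step needs a configurationally stable Z alkenyl metal at C1.

13 ⇒ 12 ⇒ 10 (through aluminate 11). The C1–I and C2–H bonds are cut back to the C1≡C2 alkyne. The free C3 hydroxyl of 10 directs a trans-hydrometalation, which places the metal, then iodine, on C1 cis to C3. This fixes the Z geometry needed two disconnections later. O2' must be masked so that only O3 directs.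

10 ⇒ 7 + 8 (through alkynylzinc 9). The C2–C3 bond is cut. Addition of the terminal alkyne 7 to enal 8 creates the C3 carbinol with its vinyl group (the future C4) in one step. The forward reaction has to control the aldehyde face by catalyst, since C2' is five atoms away.

7 ⇒ 6 ⇒ 4 + 5, and 4 ⇒ 1 + 2 (through 3). The bond between C1' and the alkyne carbon is cut (epoxide opening by acetylide 5), then the bond between the decyl chain and the epoxide-derived methylene. The C2' stereocentre thus comes unchanged from the chiral pool (1) and no asymmetric step is spent on it.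

## Alternatives that were turned down

Alternative 1: The C1=C2 alkene would be masked as a Diels–Alder adduct. Quinone A1 and cyclopentadiene A2 would combine at C1=C2 to the endo adduct A3 under a chiral cationic oxazaborolidine (triflimide counter-ion). The two ring carbonyls would then be reduced, the oxygens differentiated, and the bridge removed by retro-Diels–Alder reaction.
- For it: all six ring carbons with the right substituents come from an aromatic precursor in very few steps. The C5 methoxy group is present from the start as a vinylogous ester. One catalytic step sets the absolute configuration. On brevity of skeleton assembly it is stronger than the chosen route.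
- Against it: both carbonyls of A3 sit on the same concave/convex framework, so hydride from the open face would put the C3 and C6 oxygens cis, whereas 23 needs them trans. One centre would have to be inverted, and C6 is neopentylic next to the quaternary C1 of A3. The hindered C6 oxygen is the one to be acetylated and the accessible C3 oxygen the one to stay free, the reverse of steric preference. The cycloreversion needs strong heating of a doubly allylic acetate with an enol ether, exactly the conditions under which this ring aromatises.
- Comparison: the chosen strategy never heats or acidifies the finished ring, and sets C3 and C6 independently.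

Alternative 2: The C1–C6 bond would be closed by a Nozaki–Hiyama–Kishi reaction. The open-chain iodo-aldehyde A4 (Z alkenyl iodide at C1, aldehyde at C6) would cyclise with CrCl2/NiCl2 and a chiral sulfonamide ligand to the ring carbinol A5.
- For it: the closure forms the ring and the C6 carbinol together. It tolerates the C2' acetate, which can be in place from the start. A5 has O6 free and alone, so the end game is only acetylation and one desilylation. On protecting-group economy it is stronger than the chosen route.
- Against it: A4 requires the C4=C5 enol ether to be built on an open chain with C3 and C6 cis, as a 2-methoxy-enal. This push–pull alkene isomerises easily and is a poor electrophile. The new C6 centre forms during ring closure, where the ligand has to override the bias of the existing C3 centre. Stoichiometric chromium is needed.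
- Comparison: the chosen route sets C6 on an acyclic ketone before the ring exists. It forms the enol ether only as part of the ring, where it can only be cis.

Alternative 3: The trisubstituted C1=C2 alkene would be closed by ring-closing metathesis. Triene A6 (1,1-disubstituted alkene at C1, vinyl group on C3) would give A7 with the second-generation Grubbs catalyst, (H2IMes)(PCy3)Cl2Ru=CHPh.
- For it: ruthenium metathesis is catalytic and tolerates acetates, so both acetates are already present in A6. Forming a trisubstituted alkene in a six-membered ring is favourable. One desilylation of A7 ends the synthesis. On functional-group tolerance and end-game length it is the strongest of the four.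
- Against it: the cost is moved into A6. This needs a cis trisubstituted methyl enol ether on an open chain between two stereocentres, and a doubly allylic acetate at C6 in acyclic form, which is prone to ionisation and allylic transposition. The electron-rich C4=C5 enol ether can also engage the ruthenium carbene (Fischer carbene formation or chain cleavage) in competition with closure.
- Comparison: the chosen route avoids any acyclic enol ether by deriving the C4=C5 bond from an ester. It pays with three protecting-group operations and a stoichiometric titanium reagent.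

Key step: step 10

Assumption: the (S,S)-antipode of the ProPhenol ligand is taken as the one that delivers the alkynyl group to the Si face of enal 8, the (R,R)-ligand being taken as Re-selective for aldehydes; if the sense proves reversed, the antipodal ligand is used and nothing else changes.

## Steps

Step 1
Reactants: 1 (R)-epichlorohydrin; 2 decylmagnesium bromide
Product: 4 (R)-2-undecyloxirane, via magnesium chlorohydrin alkoxide 3 (not isolated)
Conditions: CuI (10 mol%), THF, −40 → 0 °C; then aq. NaOH, rt
Reagents that add atoms: none
Why: Copper-catalysed Grignard opening of the epoxide at its unsubstituted carbon gives chlorohydrin alkoxide 3, and base then closes the new epoxide by intramolecular Williamson displacement of the primary chloride; neither event touches the stereocentre, so the (R) configuration of 1 is carried into 4.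

Step 2
Reactants: 4 (R)-2-undecyloxirane; 5 lithium acetylide–ethylenediamine complex
Product: 6 (R)-pentadec-1-yn-4-ol
Conditions: DMSO, rt; aq. NH4Cl
Reagents that add atoms: none
Why: SN2 opening of a terminal epoxide by acetylide at the primary carbon is a standard route to terminal homopropargylic alcohols; the carbinol centre is not involved and stays (R).

Step 3
Reactants: 6 (R)-pentadec-1-yn-4-ol
Product: 7 (R)-triethyl(pentadec-1-yn-4-yloxy)silane
Conditions: TESCl, imidazole, DMF, 0 °C → rt
Reagents that add atoms: chlorotriethylsilane, CC[Si](Cl)(CC)CC
Why: Routine silylation of a secondary alcohol; masking O2' ensures that only the C3 hydroxyl can direct the later hydroalumination and that no lactone can form once the C5 ester is present.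

Step 4
Reactants: 7 (R)-triethyl(pentadec-1-yn-4-yloxy)silane; 8 acrolein
Product: 10 (3R,7R)-7-[(triethylsilyl)oxy]octadec-1-en-4-yn-3-ol, via alkynyl(methyl)zinc 9 (not isolated)
Conditions: Me2Zn, (S,S)-2,6-bis{[2-(hydroxydiphenylmethyl)pyrrolidin-1-yl]methyl}-4-methylphenol [(S,S)-ProPhenol, 20 mol%], Ph3P=O (40 mol%), toluene, 0 °C; then 8, 0–4 °C; aq. NH4Cl
Reagents that add atoms: none
Why: Catalytic asymmetric alkynylation of an enal: Me2Zn deprotonates the alkyne to alkynylzinc 9, which is delivered inside the chiral dinuclear zinc–aminoalcohol pocket to the Si face of the aldehyde, setting the new carbinol as (3R) in 10 (the ring C3 of the target, S there because the priorities change); the C2' centre is too remote to interfere.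

Step 5
Reactants: 10 (3R,7R)-7-[(triethylsilyl)oxy]octadec-1-en-4-yn-3-ol
Product: 12 (3R,4Z,7R)-5-iodo-7-[(triethylsilyl)oxy]octadeca-1,4-dien-3-ol, via cyclic alkenylaluminate 11 (not isolated)
Conditions: NaAlH2(OCH2CH2OCH3)2, THF, 0 °C → rt; EtOAc; then I2, THF, −78 → 0 °C
Reagents that add atoms: iodine, II
Why: Hydroxyl-directed trans-hydroalumination of a propargylic alcohol: the oxygen-bound aluminium hydride delivers hydride to the proximal alkyne carbon (ring C2) and aluminium to ring C1 within the five-membered aluminate 11, and iodinolysis of the C–Al bond with retention gives the Z alkenyl iodide with iodine cis to C3; the silylated O2' cannot direct and the isolated vinyl group is not reduced.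

Step 6
Reactants: 12 (3R,4Z,7R)-5-iodo-7-[(triethylsilyl)oxy]octadeca-1,4-dien-3-ol
Product: 13 tert-butyl{[(3R,4Z,7R)-5-iodo-7-[(triethylsilyl)oxy]octadeca-1,4-dien-3-yl]oxy}dimethylsilane
Conditions: TBSCl, imidazole, DMF, rt
Reagents that add atoms: tert-butylchlorodimethylsilane, CC(C)(C)[Si](C)(C)Cl
Why: Standard silylation of a secondary allylic alcohol; the tert-butyldimethylsilyl ether is chosen for O3 because it has to outlast the two triethylsilyl ethers at the end.

Step 7
Reactants: 13 tert-butyl{[(3R,4Z,7R)-5-iodo-7-[(triethylsilyl)oxy]octadeca-1,4-dien-3-yl]oxy}dimethylsilane; 14 dimethyl oxalate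
Product: 16 methyl (3Z,5R)-5-[(tert-butyldimethylsilyl)oxy]-2-oxo-3-{(2R)-2-[(triethylsilyl)oxy]tridecyl}hepta-3,6-dienoate, via alkenyllithium 15 (not isolated)
Conditions: t-BuLi (2.1 equiv), Et2O, −78 °C; then cannulated into 14 (3 equiv), THF, −78 °C; AcOH quench at −78 °C
Reagents that add atoms: none
Why: Iodine–lithium exchange of an alkenyl iodide with two equivalents of t-BuLi proceeds with retention of alkene geometry at −78 °C, and inverse addition of alkenyllithium 15 to excess oxalate diester stops at the α-keto ester because the tetrahedral adduct is stable at low temperature (acylation of an organolithium by an oxalate).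

Step 8
Reactants: 16 methyl (3Z,5R)-5-[(tert-butyldimethylsilyl)oxy]-2-oxo-3-{(2R)-2-[(triethylsilyl)oxy]tridecyl}hepta-3,6-dienoate
Product: 17 methyl (2S,3Z,5R)-5-[(tert-butyldimethylsilyl)oxy]-2-hydroxy-3-{(2R)-2-[(triethylsilyl)oxy]tridecyl}hepta-3,6-dienoate
Conditions: 1-methyl-3,3-diphenyltetrahydro-1H,3H-pyrrolo[1,2-c][1,3,2]oxazaborole [Me-CBS, 0.5–1 equiv, the enantiomer that delivers the (2S) alcohol], catecholborane, toluene, −78 °C
Reagents that add atoms: none
Why: CBS reduction of the ketone: with the α-branched alkenyl group as the large and the planar methoxycarbonyl group as the small substituent, the chosen catalyst enantiomer should deliver hydride to the face that gives the (2S) alcohol (ring C6, S), which is the epimer with O6 trans to O3 in the later ring; the centre is set by the catalyst and not by the distant C3 and C2' centres, and catecholborane at −78 °C leaves ester, alkenes and silyl ethers alone.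

Step 9
Reactants: 17 methyl (2S,3Z,5R)-5-[(tert-butyldimethylsilyl)oxy]-2-hydroxy-3-{(2R)-2-[(triethylsilyl)oxy]tridecyl}hepta-3,6-dienoate
Product: 18 methyl (2S,3Z,5R)-5-[(tert-butyldimethylsilyl)oxy]-2-[(triethylsilyl)oxy]-3-{(2R)-2-[(triethylsilyl)oxy]tridecyl}hepta-3,6-dienoate
Conditions: TESCl, imidazole, DMAP (cat.), DMF, 0 °C → rt
Reagents that add atoms: chlorotriethylsilane, CC[Si](Cl)(CC)CC
Why: Silylation of the α-hydroxy ester under mildly basic conditions that do not epimerise C6; the product is the cyclisation substrate, in which the C5 ester is the only carbonyl group.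

Step 10
Reactants: 18 methyl (2S,3Z,5R)-5-[(tert-butyldimethylsilyl)oxy]-2-[(triethylsilyl)oxy]-3-{(2R)-2-[(triethylsilyl)oxy]tridecyl}hepta-3,6-dienoate
Product: 20 (3S,6S)-3-[(tert-butyldimethylsilyl)oxy]-5-methoxy-6-[(triethylsilyl)oxy]-1-{(2R)-2-[(triethylsilyl)oxy]tridecyl}cyclohexa-1,4-diene, via C4 titanium alkylidene 19 (not isolated)
Conditions: TiCl4, TMEDA, Zn, PbCl2 (cat.), CH3CHBr2, THF–CH2Cl2, 0 → 65 °C; aq. K2CO3, filtration through basic Al2O3
Reagents that add atoms: none
Why: The reagent made from TiCl4, Zn, catalytic PbCl2, TMEDA and CH3CHBr2 is a low-valent titanium ethylidene; being too hindered to olefinate the α-branched ester quickly, it should first exchange with the only monosubstituted alkene (the vinyl group on C3) through a titanacyclobutane, expelling propene and leaving alkylidene 19. The C4 alkylidene then adds across the C5 ester carbonyl, held close by the Z C1=C2 alkene, and the oxatitanacyclobutane collapses to the C4=C5 enol ether and a titanium oxo species, the oxophilicity of titanium driving the step. The closest known reaction type is the olefinic-ester cyclisation with this reagent that gives cyclic enol ethers, together with intramolecular ester olefination by titanium alkylidenes and enol-ether–olefin ring-closing metathesis, both of which give 1-alkoxycycloalkenes. The six-membered carbocycle closes in a 6-exo-trig sense with respect to the carbonyl (C4 attacks C5 and the carbonyl oxygen leaves outside the ring), and only the cis ring alkene can form. No stereocentre is created, and C3, C6 and C2' are untouched because the medium neither ionises the allylic silyl ethers nor enolises C6. The selectivity needed is chemoselectivity: the substrate has one ester and one terminal alkene, the trisubstituted C1=C2 alkene is inert to the bulky alkylidene, and acetates are absent because they would be olefinated. Should ester ethylidenation precede the exchange, the acyclic enol ether so formed can still be closed by metathesis to the same ring.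

Step 11
Reactants: 20 (3S,6S)-3-[(tert-butyldimethylsilyl)oxy]-5-methoxy-6-[(triethylsilyl)oxy]-1-{(2R)-2-[(triethylsilyl)oxy]tridecyl}cyclohexa-1,4-diene
Product: 21 (1S,4S)-4-[(tert-butyldimethylsilyl)oxy]-2-[(2R)-2-hydroxytridecyl]-6-methoxycyclohexa-2,5-dien-1-ol
Conditions: HF·pyridine, excess pyridine, THF, 0 °C; aq. NaHCO3
Reagents that add atoms: none
Why: Fluoride-mediated desilylation in which secondary triethylsilyl ethers are cleaved far faster than a secondary tert-butyldimethylsilyl ether; the large excess of pyridine keeps the medium close to neutral so that the enol ether and the doubly allylic C3–O bond are not ionised.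

Step 12
Reactants: 21 (1S,4S)-4-[(tert-butyldimethylsilyl)oxy]-2-[(2R)-2-hydroxytridecyl]-6-methoxycyclohexa-2,5-dien-1-ol
Product: 22 (1S,4S)-2-[(2R)-2-(acetyloxy)tridecyl]-4-[(tert-butyldimethylsilyl)oxy]-6-methoxycyclohexa-2,5-dien-1-yl acetate
Conditions: Ac2O, pyridine, DMAP (cat.), CH2Cl2, 0 °C → rt
Reagents that add atoms: acetic anhydride, CC(=O)OC(C)=O
Why: DMAP-catalysed acylation of both free secondary hydroxyls under basic conditions that the enol ether tolerates; O3 is still silylated, so the acetate pattern of the target results.

Step 13
Reactants: 22 (1S,4S)-2-[(2R)-2-(acetyloxy)tridecyl]-4-[(tert-butyldimethylsilyl)oxy]-6-methoxycyclohexa-2,5-dien-1-yl acetate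
Product: 23 (1S,4S)-2-[(2R)-2-(acetyloxy)tridecyl]-4-hydroxy-6-methoxycyclohexa-2,5-dien-1-yl acetate (CNP0081579.1; C3 S, C6 S, C2' R in the numbering of the analysis)
Conditions: Bu4NF, AcOH (1:1), THF, 0 °C → rt; chromatography on Et3N-treated silica
Reagents that add atoms: none
Why: Fluoride cleavage of the remaining silyl ether; buffering with acetic acid suppresses base-induced acetate cleavage while staying too weakly acidic to ionise the C3 carbinol, and no acyl migration is possible between the 1,4-related O6 and O3.

## Compound list

1 | (R)-epichlorohydrin [(2R)-2-(chloromethyl)oxirane] | ClC[C@H]1CO1 | starting material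
2 | decylmagnesium bromide | CCCCCCCCCC[Mg]Br | starting material
3 | bromomagnesium alkoxide of (R)-1-chlorotridecan-2-ol | ClC[C@H](O[Mg]Br)CCCCCCCCCCC | intermediate
4 | (R)-2-undecyloxirane | CCCCCCCCCCC[C@@H]1CO1 | intermediate
5 | lithium acetylide–ethylenediamine complex | [Li+].[C-]#C.NCCN | starting material
6 | (R)-pentadec-1-yn-4-ol | CCCCCCCCCCC[C@H](CC#C)O | intermediate
7 | (R)-triethyl(pentadec-1-yn-4-yloxy)silane | CCCCCCCCCCC[C@H](CC#C)O[Si](CC)(CC)CC | intermediate
8 | acrolein | C=CC=O | starting material
9 | methyl[(4R)-4-(triethylsilyloxy)pentadec-1-yn-1-yl]zinc | CCCCCCCCCCC[C@H](CC#C[Zn]C)O[Si](CC)(CC)CC | intermediate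
10 | (3R,7R)-7-[(triethylsilyl)oxy]octadec-1-en-4-yn-3-ol | CCCCCCCCCCC[C@H](CC#C[C@H](O)C=C)O[Si](CC)(CC)CC | intermediate
11 | sodium salt of the cyclic alkenylaluminate from 10 (five-membered O–Al–C1=C2–C3 ring, two 2-methoxyethoxy ligands on aluminium) | [Na+].CCCCCCCCCCC[C@H](CC1=C[C@@H](C=C)O[Al-]1(OCCOC)OCCOC)O[Si](CC)(CC)CC | intermediate
12 | (3R,4Z,7R)-5-iodo-7-[(triethylsilyl)oxy]octadeca-1,4-dien-3-ol | CCCCCCCCCCC[C@H](C/C(I)=C/[C@H](O)C=C)O[Si](CC)(CC)CC | intermediate
13 | tert-butyl{[(3R,4Z,7R)-5-iodo-7-[(triethylsilyl)oxy]octadeca-1,4-dien-3-yl]oxy}dimethylsilane | CCCCCCCCCCC[C@H](C/C(I)=C/[C@H](O[Si](C)(C)C(C)(C)C)C=C)O[Si](CC)(CC)CC | intermediate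
14 | dimethyl oxalate | COC(=O)C(=O)OC | starting material
15 | alkenyllithium from 13 (lithium in place of iodine, alkene geometry retained) | CCCCCCCCCCC[C@H](C/C([Li])=C/[C@H](O[Si](C)(C)C(C)(C)C)C=C)O[Si](CC)(CC)CC | intermediate
16 | methyl (3Z,5R)-5-[(tert-butyldimethylsilyl)oxy]-2-oxo-3-{(2R)-2-[(triethylsilyl)oxy]tridecyl}hepta-3,6-dienoate | CCCCCCCCCCC[C@H](C/C(=C/[C@H](O[Si](C)(C)C(C)(C)C)C=C)C(=O)C(=O)OC)O[Si](CC)(CC)CC | intermediate
17 | methyl (2S,3Z,5R)-5-[(tert-butyldimethylsilyl)oxy]-2-hydroxy-3-{(2R)-2-[(triethylsilyl)oxy]tridecyl}hepta-3,6-dienoate | CCCCCCCCCCC[C@H](C/C(=C/[C@H](O[Si](C)(C)C(C)(C)C)C=C)[C@H](O)C(=O)OC)O[Si](CC)(CC)CC | intermediate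
18 | methyl (2S,3Z,5R)-5-[(tert-butyldimethylsilyl)oxy]-2-[(triethylsilyl)oxy]-3-{(2R)-2-[(triethylsilyl)oxy]tridecyl}hepta-3,6-dienoate (methyl ester diene, precursor of the key step) | CCCCCCCCCCC[C@H](C/C(=C/[C@H](O[Si](C)(C)C(C)(C)C)C=C)[C@H](O[Si](CC)(CC)CC)C(=O)OC)O[Si](CC)(CC)CC | intermediate
19 | C4 titanium alkylidene of 18 (drawn as the dichlorotitanium alkylidene, TMEDA ligand left out) | CCCCCCCCCCC[C@H](C/C(=C/[C@H](O[Si](C)(C)C(C)(C)C)C=[Ti](Cl)Cl)[C@H](O[Si](CC)(CC)CC)C(=O)OC)O[Si](CC)(CC)CC | intermediate
20 | (3S,6S)-3-[(tert-butyldimethylsilyl)oxy]-5-methoxy-6-[(triethylsilyl)oxy]-1-{(2R)-2-[(triethylsilyl)oxy]tridecyl}cyclohexa-1,4-diene (tris-silyl ether of the ring diene) | CCCCCCCCCCC[C@H](CC1=C[C@H](O[Si](C)(C)C(C)(C)C)C=C(OC)[C@H]1O[Si](CC)(CC)CC)O[Si](CC)(CC)CC | intermediate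
21 | (1S,4S)-4-[(tert-butyldimethylsilyl)oxy]-2-[(2R)-2-hydroxytridecyl]-6-methoxycyclohexa-2,5-dien-1-ol | CCCCCCCCCCC[C@H](CC1=C[C@H](O[Si](C)(C)C(C)(C)C)C=C(OC)[C@H]1O)O | intermediate
22 | (1S,4S)-2-[(2R)-2-(acetyloxy)tridecyl]-4-[(tert-butyldimethylsilyl)oxy]-6-methoxycyclohexa-2,5-dien-1-yl acetate | CCCCCCCCCCC[C@H](CC1=C[C@H](O[Si](C)(C)C(C)(C)C)C=C(OC)[C@H]1OC(C)=O)OC(C)=O | intermediate
23 | (1S,4S)-2-[(2R)-2-(acetyloxy)tridecyl]-4-hydroxy-6-methoxycyclohexa-2,5-dien-1-yl acetate (CNP0081579.1) | CCCCCCCCCCC[C@H](CC1=C[C@H](O)C=C(OC)[C@H]1OC(C)=O)OC(C)=O | target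

## Step count and least certain steps

Total: 13 steps. Longest linear sequence: 13 steps (from 1; the route is fully linear, and 2, 5, 8 and 14 are bought).

Step 10 (key step). The most likely failure is slow alkylidene exchange at the vinyl group, which is flanked by the branched, silyloxy-bearing C3. Direct ethylidenation of the ester would then win and give an acyclic enol ether that does not close under the titanium conditions. A second risk is aromatisation of the product by loss of a silanol during work-up. Fallback: from 18, the ester is methylenated with the CH2Br2 variant of the same titanium reagent (or with Cp2TiMe2 at 65 °C) to the 2-methoxy-1-alkene F1. F1 is then closed by enol-ether–olefin ring-closing metathesis with the second-generation Grubbs catalyst (or with Mo(=CHCMe2Ph)(=N-2,6-iPr2C6H3)[OCMe(CF3)2]2) in toluene at 60–80 °C, which rejoins the route at 20.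

Step 4. Acrolein may polymerise under the basic zinc conditions, conversion of the alkyne (used as the limiting component) may be poor, and the facial selectivity may be insufficient or opposite to the assumption. Fallback: from 7, deprotonation with n-BuLi and addition to 8 gives the C3-epimeric mixture F2 without any catalyst. A Sharpless kinetic resolution (Ti(OiPr)4, D-(−)-diisopropyl tartrate, t-BuOOH, 4 Å sieves, CH2Cl2, −20 °C) should then epoxidise the vinyl group of the (3S) epimer to the anti epoxy alcohol F3 and leave the (3R) epimer, which is 10. The sense is that of the usual rule, transposed for the fact that the alkynyl group outranks vinyl.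

Step 7. Alkenyllithium 15 may suffer 1,4-migration of silicon from O3 or O2' to C1. The oxalate may add twice. The Z enone may isomerise through reversible conjugate addition of methoxide during the quench. Fallback: from 13, a Nozaki–Hiyama–Kishi coupling with methyl glyoxylate (CrCl2, NiCl2 cat., DMSO, rt) avoids a basic carbanion and gives the hydroxy ester F4 as a mixture of C6 epimers. Dess–Martin oxidation of F4 returns to the route at 16.

Step 8. Facial selectivity may be poor because the methoxycarbonyl and alkenyl groups are not cleanly differentiated by the oxazaborolidine. The activated ketone may be reduced without the catalyst. Conjugate reduction may compete. Fallback: from 16, unselective Luche reduction (NaBH4, CeCl3·7H2O, MeOH, −78 °C) gives 17 together with its C6 epimer F5. The two diastereomers are separated by chromatography, and F5 is returned to 16 by Dess–Martin oxidation and recycled; the route is rejoined at 17.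

Step 11. Even buffered HF·pyridine may protonate the enol ether or ionise the C3–O bond, leading to hydrolysis or aromatisation. The discrimination between the triethylsilyl and tert-butyldimethylsilyl ethers may be incomplete. The same sensitivity applies to step 13. Fallback: from 20, all three silyl groups are removed with Bu4NF in THF (basic conditions, which the ring tolerates) to give triol F6. Acetylation (Ac2O, pyridine, DMAP) gives triacetate F7. A lipase (lipase B from Candida antarctica, n-butanol, tert-butyl methyl ether, 30 °C) is then used at neutral pH to remove the least hindered acetate, the one on C3 flanked by two vinylic CH groups. This arrives directly at 23 and bypasses steps 12 and 13.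

## Further compounds

F1 | step 10 | (3S,4Z,6R)-2-methoxy enol ether triene from methylenation of 18 (C5 ester carbonyl replaced by C=CH2) | CCCCCCCCCCC[C@H](C/C(=C/[C@H](O[Si](C)(C)C(C)(C)C)C=C)[C@H](O[Si](CC)(CC)CC)C(=C)OC)O[Si](CC)(CC)CC
F2 | step 4 | (7R)-7-[(triethylsilyl)oxy]octadec-1-en-4-yn-3-ol, mixture of C3 epimers | CCCCCCCCCCC[C@H](CC#CC(O)C=C)O[Si](CC)(CC)CC
F3 | step 4 | (1R,5R)-1-[(2S)-oxiran-2-yl]-5-[(triethylsilyl)oxy]hexadec-2-yn-1-ol (anti epoxy alcohol from the 3S epimer) | CCCCCCCCCCC[C@H](CC#C[C@@H](O)[C@@H]1CO1)O[Si](CC)(CC)CC
F4 | step 7 | methyl (3Z,5R)-5-[(tert-butyldimethylsilyl)oxy]-2-hydroxy-3-{(2R)-2-[(triethylsilyl)oxy]tridecyl}hepta-3,6-dienoate, mixture of C2 epimers | CCCCCCCCCCC[C@H](C/C(=C/[C@H](O[Si](C)(C)C(C)(C)C)C=C)C(O)C(=O)OC)O[Si](CC)(CC)CC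
F5 | step 8 | methyl (2R,3Z,5R)-5-[(tert-butyldimethylsilyl)oxy]-2-hydroxy-3-{(2R)-2-[(triethylsilyl)oxy]tridecyl}hepta-3,6-dienoate (C6 epimer of 17) | CCCCCCCCCCC[C@H](C/C(=C/[C@H](O[Si](C)(C)C(C)(C)C)C=C)[C@@H](O)C(=O)OC)O[Si](CC)(CC)CC
F6 | step 11 | (1S,4S)-2-[(2R)-2-hydroxytridecyl]-6-methoxycyclohexa-2,5-diene-1,4-diol (triol) | CCCCCCCCCCC[C@H](CC1=C[C@H](O)C=C(OC)[C@H]1O)O
F7 | step 11 | (1S,4S)-2-[(2R)-2-(acetyloxy)tridecyl]-6-methoxycyclohexa-2,5-diene-1,4-diyl diacetate (triacetate) | CCCCCCCCCCC[C@H](CC1=C[C@H](OC(C)=O)C=C(OC)[C@H]1OC(C)=O)OC(C)=O
A1 | alternative 1 | 2-[(2R)-2-(acetyloxy)tridecyl]-6-methoxy-1,4-benzoquinone | CCCCCCCCCCC[C@H](CC1=CC(=O)C=C(OC)C1=O)OC(C)=O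
A2 | alternative 1 | cyclopenta-1,3-diene | C1C=CC=C1
A3 | alternative 1 | endo cyclopentadiene adduct of the quinone across C1=C2 | CCCCCCCCCCC[C@H](C[C@@]12C(=O)C(OC)=CC(=O)[C@@H]1[C@@H]1C=C[C@H]2C1)OC(C)=O
A4 | alternative 2 | open-chain C6 aldehyde with Z iodoalkene at C1=C2, cis enol ether C4=C5, O3 tert-butyldimethylsilyl, O2' acetyl | CCCCCCCCCCC[C@H](C/C(I)=C/[C@H](O[Si](C)(C)C(C)(C)C)/C=C(/OC)C=O)OC(C)=O
A5 | alternative 2 | 6-hydroxy ring diene, O3 tert-butyldimethylsilyl, O2' acetyl | CCCCCCCCCCC[C@H](CC1=C[C@H](O[Si](C)(C)C(C)(C)C)C=C(OC)[C@H]1O)OC(C)=O
A6 | alternative 3 | open-chain triene with 1,1-disubstituted alkene at C1, vinyl group on C3, cis enol ether C4=C5, O3 triethylsilyl, O6 and O2' acetyl | CCCCCCCCCCC[C@H](CC(=C)[C@H](OC(C)=O)/C(OC)=C\[C@@H](O[Si](CC)(CC)CC)C=C)OC(C)=O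
A7 | alternative 3 | 3-O-triethylsilyl ether of the target | CCCCCCCCCCC[C@H](CC1=C[C@H](O[Si](CC)(CC)CC)C=C(OC)[C@H]1OC(C)=O)OC(C)=O
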